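**Strategy.** The cyclohexene is not made by a [4+2] dimerisation. Its C1(Me)(alkenyl)–C6(H)(indolyl)–C5=C4(Me) array is a γ,δ-unsaturated acid retron once the styryl carbon on C1 is read as a carboxyl group. The key step is therefore an Ireland–Claisen ring contraction: the silyl ketene acetal of a (2R)-2-methyl-2-[(E)-2-arylethenyl]-δ-valerolactone rearranges through an enforced boat, forming the C1–C6 bond, closing the carbocycle, placing the C4=C5 alkene and setting both stereocentres by transfer of one carbinol centre taken from (R)-linalool. The precursor is a simple δ-lactone (α-methyl epimers converge); both reverse-prenylated indoles arrive by E-selective olefination with one isatin-derived phosphonate.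

Key step: step 11

Assumption: (R)-(−)-linalool of high enantiomeric purity and methyl isatin-5-carboxylate are taken as commercial; the enantiomeric purity of the route is that of the linalool used.

**Step 1**
Reactants: 1 (R)-(−)-linalool
Product: 2 (5R)-5-ethenyl-5-methyloxolan-2-ol (lactol; anomeric mixture)
Conditions: O3 (1 equiv, Sudan Red 7B end point), CH2Cl2/MeOH, −78 °C; then Me2S, −78 °C → rt
Reagents that add atoms: ozone, O=[O+][O-]
Why: Chemoselective ozonolysis with reductive work-up, in which electrophilic ozone should cleave the trisubstituted C6=C7 alkene well before the vinyl group deactivated by the allylic C–O bond, and the resulting 4-hydroxy aldehyde closes to the five-membered lactol without touching the carbinol centre.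

**Step 2**
Reactants: 2 (5R)-5-ethenyl-5-methyloxolan-2-ol
Product: 4 (2R,6RS)-2-ethenyl-6-methoxy-2-methyloxane, via enol ether 3 (not isolated)
Conditions: MeOCH2PPh3Cl, KOtBu, THF, 0 °C → rt; then PPTS (cat.), CH2Cl2, rt
Reagents that add atoms: (methoxymethyl)triphenylphosphonium chloride, COC[P+](c1ccccc1)(c1ccccc1)c1ccccc1.[Cl-]
Why: Wittig methoxymethylenation of the open hydroxy-aldehyde form of the lactol adds the missing carbon as an enol ether, and acid-catalysed addition of the tertiary hydroxyl to the enol ether (the reaction type of THP-ether formation) should close the six-membered mixed acetal.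

**Step 3**
Reactants: 4 (2R,6RS)-2-ethenyl-6-methoxy-2-methyloxane
Product: 5 (2R,6RS)-6-methoxy-2-methyloxane-2-carbaldehyde
Conditions: O3, CH2Cl2, −78 °C; then PPh3, → rt
Reagents that add atoms: ozone, O=[O+][O-]
Why: Ozonolysis of the only remaining C=C bond (acetals react with ozone far more slowly at −78 °C) should give the non-enolisable α-alkoxy aldehyde with the quaternary centre unchanged.

**Step 4**
Reactants: 6 methyl 2,3-dioxo-2,3-dihydro-1H-indole-5-carboxylate (methyl isatin-5-carboxylate); 7 1-bromo-3-methylbut-2-ene (prenyl bromide)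
Product: 8 methyl (3RS)-3-hydroxy-3-(2-methylbut-3-en-2-yl)-2-oxo-2,3-dihydro-1H-indole-5-carboxylate
Conditions: In powder, THF/H2O, rt
Reagents that add atoms: none
Why: Indium-mediated Barbier allylation, in which the prenylindium species adds to the electrophilic C3 ketone through a six-membered cyclic (SE2') transition state, so the bond forms at the γ-carbon and installs the 1,1-dimethylallyl group; the ester and lactam are inert and the new centre (racemic) is removed in step 5.

**Step 5**
Reactants: 8 methyl (3RS)-3-hydroxy-3-(2-methylbut-3-en-2-yl)-2-oxo-2,3-dihydro-1H-indole-5-carboxylate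
Product: 9 [3-(2-methylbut-3-en-2-yl)-1H-indol-5-yl]methanol
Conditions: LiAlH4, THF, 0 °C → reflux
Reagents that add atoms: none
Why: Classical LiAlH4 reduction of a 3-substituted dioxindole to the 3-substituted indole (lactam reduction, then loss of the C3 hydroxyl as water with aromatisation), and the ester is reduced to the benzylic alcohol in the same operation.

**Step 6**
Reactants: 9 [3-(2-methylbut-3-en-2-yl)-1H-indol-5-yl]methanol
Product: 10 diethyl {[3-(2-methylbut-3-en-2-yl)-1H-indol-5-yl]methyl}phosphonate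
Conditions: P(OEt)3, ZnI2, THF, reflux
Reagents that add atoms: triethyl phosphite, CCOP(OCC)OCC
Why: ZnI2-promoted direct conversion of a benzylic alcohol into the phosphonate (phosphite exchange followed by a Lewis-acid-assisted Arbuzov-type rearrangement) avoids an unstable electron-rich benzylic halide, and the blocked C3 position prevents self-alkylation.

**Step 7**
Reactants: 10 diethyl {[3-(2-methylbut-3-en-2-yl)-1H-indol-5-yl]methyl}phosphonate
Product: 11 tert-butyl 5-[(diethoxyphosphoryl)methyl]-3-(2-methylbut-3-en-2-yl)-1H-indole-1-carboxylate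
Conditions: Boc2O, DMAP (cat.), MeCN, rt
Reagents that add atoms: di-tert-butyl dicarbonate, CC(C)(C)OC(=O)OC(=O)OC(C)(C)C
Why: DMAP-catalysed N-acylation of the indole removes the acidic N–H before the enolate steps and makes the arene less electron-rich, which protects the later tertiary allylic C–O intermediates against ionisation.

**Step 8**
Reactants: 5 (2R,6RS)-6-methoxy-2-methyloxane-2-carbaldehyde; 11 tert-butyl 5-[(diethoxyphosphoryl)methyl]-3-(2-methylbut-3-en-2-yl)-1H-indole-1-carboxylate
Product: 12 tert-butyl 5-{(E)-2-[(2R,6RS)-6-methoxy-2-methyloxan-2-yl]ethenyl}-3-(2-methylbut-3-en-2-yl)-1H-indole-1-carboxylate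
Conditions: KHMDS, THF, −78 °C → rt
Reagents that add atoms: none
Why: Horner–Wadsworth–Emmons olefination of a non-enolisable aldehyde with a benzylic phosphonate anion should give the (E)-alkene under thermodynamic control, and the tertiary ether centre takes no part.

**Step 9**
Reactants: 12 tert-butyl 5-{(E)-2-[(2R,6RS)-6-methoxy-2-methyloxan-2-yl]ethenyl}-3-(2-methylbut-3-en-2-yl)-1H-indole-1-carboxylate
Product: 14 tert-butyl 5-{(E)-2-[(2R)-2-methyl-6-oxooxan-2-yl]ethenyl}-3-(2-methylbut-3-en-2-yl)-1H-indole-1-carboxylate, via lactol 13 (not isolated)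
Conditions: PPTS, acetone/H2O, 45 °C; then TPAP (cat.), NMO, 4 Å MS, CH2Cl2, rt
Reagents that add atoms: water, O
Why: Mild acid hydrolysis of the 2-methoxyoxane acetal through its cyclic oxocarbenium ion followed by Ley–Griffith oxidation of the lactol should give the δ-lactone under conditions that leave the N-Boc group, the alkenes and the quaternary centre alone.

**Step 10**
Reactants: 14 tert-butyl 5-{(E)-2-[(2R)-2-methyl-6-oxooxan-2-yl]ethenyl}-3-(2-methylbut-3-en-2-yl)-1H-indole-1-carboxylate
Product: 15 tert-butyl 5-{(E)-2-[(2R,5RS)-2,5-dimethyl-6-oxooxan-2-yl]ethenyl}-3-(2-methylbut-3-en-2-yl)-1H-indole-1-carboxylate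
Conditions: LDA, THF, −78 °C; MeI, −78 → −40 °C
Reagents that add atoms: iodomethane, CI
Why: Kinetic lithium enolate alkylation of the δ-lactone with iodomethane, where the new α-centre needs no control because it becomes sp2 in the next step.

**Step 11**
Reactants: 15 tert-butyl 5-{(E)-2-[(2R,5RS)-2,5-dimethyl-6-oxooxan-2-yl]ethenyl}-3-(2-methylbut-3-en-2-yl)-1H-indole-1-carboxylate
Product: 18 (1S,2S)-2-[1-(tert-butoxycarbonyl)-3-(2-methylbut-3-en-2-yl)-1H-indol-5-yl]-1,4-dimethylcyclohex-3-ene-1-carboxylic acid, via silyl ketene acetal 16 (not isolated), via trimethylsilyl ester 17 (not isolated)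
Conditions: LDA, TMSCl, THF, −78 °C → rt; then PhMe, 100 °C; 1 M HCl work-up
Reagents that add atoms: none
Why: Enolisation and O-silylation turn both C5 epimers of 15 into the single cyclic silyl ketene acetal 16, which on heating undergoes a concerted suprafacial [3,3]-sigmatropic shift of its allyl ketene-acetal unit (Ireland–Claisen rearrangement in its known lactone ring-contraction form), and hydrolysis of silyl ester 17 gives the acid. The ring closes by C–C bond formation between the ketene acetal α-carbon and the aryl-bearing alkene terminus while the allylic C–O bond of the lactone breaks, so the six-membered lactone is traded for the six-membered carbocycle with the new C=C at C3=C4 and the carboxyl group exocyclic on the new quaternary carbon. Because the reacting termini are tied together by the CH2CH2 tether of the dihydropyran ring, only a boat-like transition state with the alkenyl group axial can be reached. In this boat the (E)-aryl group sits in the outside position and ends up cis to the carboxyl group and trans to the methyl group, which fixes the relative configuration of the quaternary and the benzylic centre. The (R) carbinol centre decides from which face the alkene reaches the ketene acetal, so the (1S,2S) acid should form by 1,3-chirality transfer as that centre becomes the sp2 ring carbon. The step needs the concerted shift to outrun heterolysis of the tertiary allylic C–O bond and C-silylation, which the electron-withdrawing N-Boc group, the non-polar solvent and in situ O-silylation of the tetrasubstituted enolate are there to secure.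

**Step 12**
Reactants: 18 (1S,2S)-2-[1-(tert-butoxycarbonyl)-3-(2-methylbut-3-en-2-yl)-1H-indol-5-yl]-1,4-dimethylcyclohex-3-ene-1-carboxylic acid
Product: 19 {(1S,2S)-1,4-dimethyl-2-[3-(2-methylbut-3-en-2-yl)-1H-indol-5-yl]cyclohex-3-en-1-yl}methanol
Conditions: LiAlH4, THF, 0 °C → reflux
Reagents that add atoms: none
Why: LiAlH4 reduction of the hindered acid to the neopentyl alcohol should also cleave the N-acyl-type Boc carbamate (hydride attack at the carbamate carbonyl with indolide as leaving group), and isolated alkenes and both stereocentres are unaffected.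

**Step 13**
Reactants: 19 {(1S,2S)-1,4-dimethyl-2-[3-(2-methylbut-3-en-2-yl)-1H-indol-5-yl]cyclohex-3-en-1-yl}methanol
Product: 20 (1S,2S)-1,4-dimethyl-2-[3-(2-methylbut-3-en-2-yl)-1H-indol-5-yl]cyclohex-3-ene-1-carbaldehyde
Conditions: TPAP (cat.), NMO, 4 Å MS, CH2Cl2, rt
Reagents that add atoms: none
Why: Ley–Griffith oxidation of the primary alcohol should stop at the aldehyde, which has no α-hydrogen and therefore cannot epimerise.

**Step 14**
Reactants: 20 (1S,2S)-1,4-dimethyl-2-[3-(2-methylbut-3-en-2-yl)-1H-indol-5-yl]cyclohex-3-ene-1-carbaldehyde; 11 tert-butyl 5-[(diethoxyphosphoryl)methyl]-3-(2-methylbut-3-en-2-yl)-1H-indole-1-carboxylate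
Product: 22 5-[(E)-2-{(1R,2R)-1,4-dimethyl-2-[3-(2-methylbut-3-en-2-yl)-1H-indol-5-yl]cyclohex-3-en-1-yl}ethenyl]-3-(2-methylbut-3-en-2-yl)-1H-indole (target), via N-Boc alkene 21 (not isolated)
Conditions: KHMDS (2.2 equiv), THF, −78 °C → rt; then NaOMe, MeOH, rt
Reagents that add atoms: none
Why: Horner–Wadsworth–Emmons olefination of the non-enolisable neopentyl aldehyde should give the (E)-alkene (one equivalent of base is taken up by the free indole N–H), and methoxide-mediated methanolysis removes the N-Boc group of the new indole unit in the same flask.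

**Compound list**
1 | (3R)-3,7-dimethylocta-1,6-dien-3-ol, (R)-(−)-linalool | C=C[C@](C)(O)CCC=C(C)C | starting material
2 | (5R)-5-ethenyl-5-methyloxolan-2-ol | C=C[C@@]1(C)CCC(O)O1 | intermediate
3 | (3R)-7-methoxy-3-methylhepta-1,6-dien-3-ol (E/Z mixture; not isolated) | COC=CCC[C@@](C)(O)C=C | intermediate
4 | (2R,6RS)-2-ethenyl-6-methoxy-2-methyloxane | C=C[C@@]1(C)CCCC(OC)O1 | intermediate
5 | (2R,6RS)-6-methoxy-2-methyloxane-2-carbaldehyde | O=C[C@@]1(C)CCCC(OC)O1 | intermediate
6 | methyl 2,3-dioxo-2,3-dihydro-1H-indole-5-carboxylate | COC(=O)c1ccc2NC(=O)C(=O)c2c1 | starting material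
7 | 1-bromo-3-methylbut-2-ene | CC(C)=CCBr | starting material
8 | methyl (3RS)-3-hydroxy-3-(2-methylbut-3-en-2-yl)-2-oxo-2,3-dihydro-1H-indole-5-carboxylate | COC(=O)c1ccc2NC(=O)C(O)(C(C)(C)C=C)c2c1 | intermediate
9 | [3-(2-methylbut-3-en-2-yl)-1H-indol-5-yl]methanol | OCc1ccc2[nH]cc(C(C)(C)C=C)c2c1 | intermediate
10 | diethyl {[3-(2-methylbut-3-en-2-yl)-1H-indol-5-yl]methyl}phosphonate | CCOP(=O)(OCC)Cc1ccc2[nH]cc(C(C)(C)C=C)c2c1 | intermediate
11 | tert-butyl 5-[(diethoxyphosphoryl)methyl]-3-(2-methylbut-3-en-2-yl)-1H-indole-1-carboxylate | CCOP(=O)(OCC)Cc1ccc2c(c1)c(C(C)(C)C=C)cn2C(=O)OC(C)(C)C | intermediate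
12 | tert-butyl 5-{(E)-2-[(2R,6RS)-6-methoxy-2-methyloxan-2-yl]ethenyl}-3-(2-methylbut-3-en-2-yl)-1H-indole-1-carboxylate | COC1CCC[C@](C)(/C=C/c2ccc3c(c2)c(C(C)(C)C=C)cn3C(=O)OC(C)(C)C)O1 | intermediate
13 | tert-butyl 5-{(E)-2-[(2R,6RS)-6-hydroxy-2-methyloxan-2-yl]ethenyl}-3-(2-methylbut-3-en-2-yl)-1H-indole-1-carboxylate (not isolated) | OC1CCC[C@](C)(/C=C/c2ccc3c(c2)c(C(C)(C)C=C)cn3C(=O)OC(C)(C)C)O1 | intermediate
14 | tert-butyl 5-{(E)-2-[(2R)-2-methyl-6-oxooxan-2-yl]ethenyl}-3-(2-methylbut-3-en-2-yl)-1H-indole-1-carboxylate | O=C1CCC[C@](C)(/C=C/c2ccc3c(c2)c(C(C)(C)C=C)cn3C(=O)OC(C)(C)C)O1 | intermediate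
15 | tert-butyl 5-{(E)-2-[(2R,5RS)-2,5-dimethyl-6-oxooxan-2-yl]ethenyl}-3-(2-methylbut-3-en-2-yl)-1H-indole-1-carboxylate | CC1CC[C@](C)(/C=C/c2ccc3c(c2)c(C(C)(C)C=C)cn3C(=O)OC(C)(C)C)OC1=O | intermediate
16 | tert-butyl 5-{(E)-2-[(2R)-2,5-dimethyl-6-(trimethylsilyloxy)-3,4-dihydro-2H-pyran-2-yl]ethenyl}-3-(2-methylbut-3-en-2-yl)-1H-indole-1-carboxylate (not isolated) | C[Si](C)(C)OC1=C(C)CC[C@](C)(/C=C/c2ccc3c(c2)c(C(C)(C)C=C)cn3C(=O)OC(C)(C)C)O1 | intermediate
17 | trimethylsilyl (1S,2S)-2-[1-(tert-butoxycarbonyl)-3-(2-methylbut-3-en-2-yl)-1H-indol-5-yl]-1,4-dimethylcyclohex-3-ene-1-carboxylate (not isolated) | C[Si](C)(C)OC(=O)[C@@]1(C)CCC(C)=C[C@H]1c1ccc2c(c1)c(C(C)(C)C=C)cn2C(=O)OC(C)(C)C | intermediate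
18 | (1S,2S)-2-[1-(tert-butoxycarbonyl)-3-(2-methylbut-3-en-2-yl)-1H-indol-5-yl]-1,4-dimethylcyclohex-3-ene-1-carboxylic acid | OC(=O)[C@@]1(C)CCC(C)=C[C@H]1c1ccc2c(c1)c(C(C)(C)C=C)cn2C(=O)OC(C)(C)C | intermediate
19 | {(1S,2S)-1,4-dimethyl-2-[3-(2-methylbut-3-en-2-yl)-1H-indol-5-yl]cyclohex-3-en-1-yl}methanol | OC[C@@]1(C)CCC(C)=C[C@H]1c1ccc2[nH]cc(C(C)(C)C=C)c2c1 | intermediate
20 | (1S,2S)-1,4-dimethyl-2-[3-(2-methylbut-3-en-2-yl)-1H-indol-5-yl]cyclohex-3-ene-1-carbaldehyde | O=C[C@@]1(C)CCC(C)=C[C@H]1c1ccc2[nH]cc(C(C)(C)C=C)c2c1 | intermediate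
21 | tert-butyl 5-[(E)-2-{(1R,2R)-1,4-dimethyl-2-[3-(2-methylbut-3-en-2-yl)-1H-indol-5-yl]cyclohex-3-en-1-yl}ethenyl]-3-(2-methylbut-3-en-2-yl)-1H-indole-1-carboxylate (not isolated) | C=CC(C)(C)c1cn(C(=O)OC(C)(C)C)c2ccc(/C=C/[C@@]3(C)CCC(C)=C[C@H]3c3ccc4[nH]cc(C(C)(C)C=C)c4c3)cc12 | intermediate
22 | 5-[(E)-2-{(1R,2R)-1,4-dimethyl-2-[3-(2-methylbut-3-en-2-yl)-1H-indol-5-yl]cyclohex-3-en-1-yl}ethenyl]-3-(2-methylbut-3-en-2-yl)-1H-indole | C=CC(C)(C)c1c[nH]c2ccc(/C=C/[C@@]3(C)CCC(C)=C[C@H]3c3ccc4[nH]cc(C(C)(C)C=C)c4c3)cc12 | target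

**Step count.** Total: 14 steps. Longest linear sequence: 11 steps (steps 4–14, from 6); the linalool line is 10 steps.

**Steps most likely to fail**

Step 11 (key step). Heterolysis of the tertiary allylic C–O bond to an ion pair, or C-silylation of the enolate, could compete with the concerted shift and erode chirality transfer; the congested quaternary–tertiary bond formation could also be slow. The fallback builds the ring by a catalytic enantioselective Diels–Alder reaction instead. It sets out from 11: Horner–Wadsworth–Emmons olefination with methacrolein (KHMDS, THF) should give the diene tert-butyl 5-[(1E)-3-methylbuta-1,3-dien-1-yl]-3-(2-methylbut-3-en-2-yl)-1H-indole-1-carboxylate F1. Cycloaddition of this diene with methacrolein under a chiral oxazaborolidinium Lewis acid (CH2Cl2, −78 °C) should give tert-butyl 5-[(1S,6S)-6-formyl-3,6-dimethylcyclohex-2-en-1-yl]-3-(2-methylbut-3-en-2-yl)-1H-indole-1-carboxylate F2. The 1-aryl and 3-methyl groups reinforce the needed regiochemistry, the formyl group is expected endo, and the catalyst enantiomer would be chosen for the (1S,6S) adduct. NaOMe/MeOH removes the Boc group and the route is rejoined at 20.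

Step 14. Addition of the bulky phosphonate anion to the neopentyl aldehyde may be slow and reversible, so that olefination stalls. The fallback uses a smaller, more reactive phosphonium ylide and corrects the geometry afterwards. It sets out from 9 and 20: 9 with PPh3·HBr (MeCN, reflux) should give {[3-(2-methylbut-3-en-2-yl)-1H-indol-5-yl]methyl}triphenylphosphonium bromide F3. Its ylide (LiHMDS, THF; formed without deprotonating either N–H) reacts with 20 to give the alkene as an E/Z mixture, the Z component being 5-[(Z)-2-{(1R,2R)-1,4-dimethyl-2-[3-(2-methylbut-3-en-2-yl)-1H-indol-5-yl]cyclohex-3-en-1-yl}ethenyl]-3-(2-methylbut-3-en-2-yl)-1H-indole F4. Thiyl-radical equilibration (PhSSPh cat., hν) should convert this to the E isomer, arriving at 22.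

Step 9. Acid-induced ionisation or dehydration at the tertiary allylic, aryl-conjugated C–O position could compete with acetal hydrolysis. The fallback forms the lactone before the arene is attached, so no acid is used afterwards. It sets out from 4: PPTS in aqueous acetone, then TPAP/NMO, should give (6R)-6-ethenyl-6-methyloxan-2-one F5. LDA/MeI gives (3RS,6R)-6-ethenyl-3,6-dimethyloxan-2-one F6. Ozonolysis (O3; PPh3) gives (2R,5RS)-2,5-dimethyl-6-oxooxane-2-carbaldehyde F7. Horner–Wadsworth–Emmons olefination with the potassium anion of 11 (inverse addition at −78 °C to limit acyl migration and enolisation) rejoins the route at 15.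

**Further compounds**
F1 | step 11 | tert-butyl 5-[(1E)-3-methylbuta-1,3-dien-1-yl]-3-(2-methylbut-3-en-2-yl)-1H-indole-1-carboxylate | C=C(C)/C=C/c1ccc2c(c1)c(C(C)(C)C=C)cn2C(=O)OC(C)(C)C
F2 | step 11 | tert-butyl 5-[(1S,6S)-6-formyl-3,6-dimethylcyclohex-2-en-1-yl]-3-(2-methylbut-3-en-2-yl)-1H-indole-1-carboxylate | O=C[C@@]1(C)CCC(C)=C[C@H]1c1ccc2c(c1)c(C(C)(C)C=C)cn2C(=O)OC(C)(C)C
F3 | step 14 | {[3-(2-methylbut-3-en-2-yl)-1H-indol-5-yl]methyl}triphenylphosphonium bromide | C=CC(C)(C)c1c[nH]c2ccc(C[P+](c3ccccc3)(c3ccccc3)c3ccccc3)cc12.[Br-]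
F4 | step 14 | 5-[(Z)-2-{(1R,2R)-1,4-dimethyl-2-[3-(2-methylbut-3-en-2-yl)-1H-indol-5-yl]cyclohex-3-en-1-yl}ethenyl]-3-(2-methylbut-3-en-2-yl)-1H-indole | C=CC(C)(C)c1c[nH]c2ccc(/C=C\[C@@]3(C)CCC(C)=C[C@H]3c3ccc4[nH]cc(C(C)(C)C=C)c4c3)cc12
F5 | step 9 | (6R)-6-ethenyl-6-methyloxan-2-one | C=C[C@@]1(C)CCCC(=O)O1
F6 | step 9 | (3RS,6R)-6-ethenyl-3,6-dimethyloxan-2-one | C=C[C@@]1(C)CCC(C)C(=O)O1
F7 | step 9 | (2R,5RS)-2,5-dimethyl-6-oxooxane-2-carbaldehyde | O=C[C@@]1(C)CCC(C)C(=O)O1
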